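The easy step comes first: the last 4 readings of the ochre flask lie between 9.3% and 9.7% against a scatter of 0.3 percentage points, so we call the line flat and take its mean, 9.55%.

| setting | ochre | flask |
|---|---|---|
| solid substrate | 0.80 M | 0.80 M |
| reagent | 0.96 M | 0.960 M |
| temperature | 25 °C | 25 °C |
| remark | the very flask that is asked about, followed so far |  |
| time |  | 6.0 h |

ochre run (percent of the solid substrate charged)

| time / min | target / % |
|---|---|
| 60.0 | 13.7 |
| 120 | 10.8 |
| 180 | 9.7 |
| 240 | 9.6 |
| 300 | 9.3 |
| 360 | 9.6 |

(each reading ± 0.3 percentage points)

- given per volume of solution although it is solid: solid substrate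
- removed target is counted in
- the numbers in the tables scatter by 0.3 percentage points (one standard deviation)
- at the start none of the solid substrate is in solution
- additions bring no volume worth counting

- Thursday's: at 6.0 h raise the temperature by 25 K, then wait 2.0 h
- Tuesday's: change nothing and wait 2.0 h more
- Sunday's: at 6.0 h add reagent, 50.0% of the amount charged, then wait 2.0 h
- Saturday's: at 6.0 h take out 90% of the target then present, then wait 2.0 h

- target, in percent of the solid substrate first charged, at 6.0 h
- the remedy with the largest gain of target, or "none" below 2 percentage points (Thursday's / Tuesday's / Sunday's / Saturday's / none)
- target present, with what was taken out counted in, in percent of the solid substrate first charged, after Thursday's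
- target present, with what was taken out counted in, in percent of the solid substrate first charged, after Sunday's

Should the next run be left, heated, fed or drained? In molar terms that plateau is f = 7.96% of the charged reagent; we call f the plateau yield on reagent, the share of the charged reagent standing as target once the line is flat. The ochre flask holds more reagent than solid substrate, so we bet that the flat line is a balance (an equilibrium), with target following reagent at frozen f.

The readings also suggest how fast the ochre flask returns to its line. Target stood 4.1 points above the plateau at 60.0 min and 1.3 points above it at 120 min, so the excess halves in about 34.7 min. That is shorter than the 2.0 h of waiting, and a disturbed flask should cover 90.9% of its way back.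

Tuesday's then gains nothing. Sunday's raises the reagent by 50.0%, which at frozen f gains 4.3 points and gives 13.9%. On the same bet, Saturday's should let the balance refill what was taken out and gain 7.8 points, more than Sunday's. A single temperature gives us no number for Thursday's, so our choice is Saturday's, with 9.55% now.

The forecast differs: it gives 9.5% now, 9.5% after Thursday's, 6% after Sunday's and none as the remedy, reading the line as “stopped by exhausted reagent”.

The flask gives 9.60% now and Thursday's as the best remedy, with a gain of 11 points and 20.2% of target. Saturday's gains 7.6 points, and Sunday's gains 2.1 points, reaching 11.7%.

    starting material + reagent ⇌ target (K = 0.590 L mol⁻¹, k = 0.0139 L mol⁻¹ s⁻¹, Ea = 57.0 kJ mol⁻¹, ΔH = 13.0 kJ mol⁻¹)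
    starting material + reagent ⇌ isomer of the product A (K = 2.90 L mol⁻¹, k = 4.52 × 10⁻⁴ L mol⁻¹ s⁻¹, Ea = 64.0 kJ mol⁻¹, ΔH = −23.0 kJ mol⁻¹)
    target ⇌ isomer of the product B (K = 0.741, k = 0.00775 s⁻¹, Ea = 91.0 kJ mol⁻¹, ΔH = −51.0 kJ mol⁻¹)
    solid substrate ⇌ starting material, rate k4*(cs4 - [starting material]) while solid is left; crystals form when [starting material] > cs4 (solubility = 0.390 M, k = 0.00383 s⁻¹)
    (constants at 25 °C)

In this flask at 360 min, target relaxes with starting material and reagent, by that step alone and both ways together, in a half-life of 0.341 min, far shorter than the 41.6 min by which half the turnover to isomer of the product A up to that time is done. At that time, isomer of the product A holds 47.1% of the solid substrate charged, and 46.8% of the reagent charged remains. After Sunday's, f with the added reagent gives 13.9% for this flask, which holds 11.7%. For the neighbour flask with 0.24 M of reagent, f gives 2.39%, and that flask holds 2.73%.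

The earlier runs and the new flask were computed from invented constants, and the scatter is random.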